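**Retrosynthetic overview**
- The ten-membered ring is formed last, by closing C3–C4 in an NHC-catalysed intramolecular aldehyde-to-ketone benzoin reaction: the C3 aldehyde becomes an acyl-anion equivalent and adds to the C4 methyl ketone, which also sets C4.
- The seco keto-aldehyde comes from one ozonolysis that cleaves two trisubstituted alkenes and unmasks both carbonyls.
- C7–C8 is made by adding an allylchromium, generated from a 3-(bromomethyl)butenolide, to an α-(isovaleryloxy) aldehyde; this gives the α-methylene lactone and sets C7 and C8.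
- The butenolide (first ring, by RCM) comes from tiglaldehyde via Brown syn-alkoxyallylboration (C5, C6), isobutyrylation and a 2-(bromomethyl)acrylate ester.
- The aldehyde comes from (R)-citronellal (C10) by enamine α-acyloxylation (C9).

Assumption: 3-(methoxymethoxy)prop-1-ene, (+)-Ipc2BOMe and (R)-2-(triphenylmethyl)pyrrolidine are bought; C-numbers below are the germacrane positions of the target (C1–C10 ring, C11–C13 lactone and methylene, C14 and C15 methyls).

**Route**

Step 1
Reactants: 1 3-methylbutanoyl chloride (2 equiv)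
Product: 2 bis(3-methylbutanoyl) peroxide
Conditions: 30% aq H2O2 (0.55 equiv relative to 1), pyridine (1.1 equiv), Et2O, −10 to 0 °C; kept as a titrated solution and used at once
Reagents that add atoms: hydrogen peroxide, OO; 3-methylbutanoyl chloride (the second equivalent of 1), CC(C)CC(=O)Cl
Why: Schotten–Baumann-type double acylation in which each O–H of hydrogen peroxide is acylated by one molecule of 1, so two equivalents of the acid chloride give the symmetrical diacyl peroxide.

Step 2
Reactants: 3 (R)-citronellal; 2 bis(3-methylbutanoyl) peroxide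
Product: 4 (2R,3R)-3,7-dimethyl-1-oxooct-6-en-2-yl 3-methylbutanoate
Conditions: (R)-2-(triphenylmethyl)pyrrolidine (10 mol %), hydroquinone (10 mol %), THF, 0 °C; crude aldehyde used directly
Reagents that add atoms: none
Why: Proposed new method: the enamine α-acyloxylation of aldehydes, known with dibenzoyl peroxide, is extended to an aliphatic diacyl peroxide; the E-enamine of 3 attacks the O–O bond on the face left open by the trityl shield, so the catalyst sets C9 as R irrespective of the C10 methyl; the closest known reaction is the organocatalytic α-benzoyloxylation of aldehydes.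

Step 3
Reactants: 5 (E)-2-methylbut-2-enal (tiglaldehyde); 6 3-(methoxymethoxy)prop-1-ene
Product: 9 (3S,4S,5E)-3-(methoxymethoxy)-5-methylhepta-1,5-dien-4-ol, via allyllithium 7 (not isolated), via allylborane 8 (not isolated)
Conditions: 6, s-BuLi, THF, −78 °C; (+)-Ipc2BOMe; BF3·OEt2; 5, −78 °C; then NaOH, H2O2, rt
Reagents that add atoms: none
Why: Brown alkoxyallylboration; the Z-γ-alkoxyallylborane reacts through a chair Zimmerman–Traxler transition state (syn, threo diol pattern) and the isopinocampheyl groups from (+)-Ipc2BOMe direct attack to the Re face of 5, which sets C5 and C6.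

Step 4
Reactants: 9 (3S,4S,5E)-3-(methoxymethoxy)-5-methylhepta-1,5-dien-4-ol
Product: 10 (3S,4S,5E)-3-(methoxymethoxy)-5-methylhepta-1,5-dien-4-yl 2-methylpropanoate
Conditions: i-PrCOCl, pyridine, DMAP (cat.), CH2Cl2, 0 °C to rt
Reagents that add atoms: isobutyryl chloride, CC(C)C(=O)Cl
Why: DMAP-catalysed acylation of the only free hydroxyl (C5) installs the isobutyrate without touching a stereocentre.

Step 5
Reactants: 10 (3S,4S,5E)-3-(methoxymethoxy)-5-methylhepta-1,5-dien-4-yl 2-methylpropanoate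
Product: 11 (3S,4S,5E)-3-hydroxy-5-methylhepta-1,5-dien-4-yl 2-methylpropanoate
Conditions: ZnBr2, n-PrSH, CH2Cl2, 0 °C, 10 min
Reagents that add atoms: none
Why: Lewis acid and thiol cleave the methoxymethyl acetal (the thiol traps the oxocarbenium ion) under non-basic conditions that leave the allylic ester in place and avoid 1,2-acyl migration.

Step 6
Reactants: 11 (3S,4S,5E)-3-hydroxy-5-methylhepta-1,5-dien-4-yl 2-methylpropanoate; 12 2-(bromomethyl)prop-2-enoic acid
Product: 14 (3S,4S,5E)-5-methyl-4-(2-methylpropanoyloxy)hepta-1,5-dien-3-yl 2-(bromomethyl)prop-2-enoate, via acid chloride 13 (not isolated)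
Conditions: 12, (COCl)2, DMF (cat.), CH2Cl2, 0 °C to rt; then 11, 2,6-lutidine, CH2Cl2, −20 to 0 °C
Reagents that add atoms: none
Why: Esterification of the C6 alcohol by the in situ acid chloride, with a hindered pyridine base that does not displace the allylic bromide.

Step 7
Reactants: 14 (3S,4S,5E)-5-methyl-4-(2-methylpropanoyloxy)hepta-1,5-dien-3-yl 2-(bromomethyl)prop-2-enoate
Product: 15 (1S,2E)-1-[(2S)-4-(bromomethyl)-5-oxo-2,5-dihydrofuran-2-yl]-2-methylbut-2-en-1-yl 2-methylpropanoate
Conditions: second-generation Hoveyda–Grubbs catalyst (H2IMes)Cl2Ru=CH(C6H4-2-OiPr) (10 mol %), toluene (5 mM), 80 °C, Ar sparge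
Reagents that add atoms: none
Why: Ring-closing metathesis of the vinyl group with the acrylate closes the butenolide with loss of ethene; the trisubstituted tiglyl alkene cannot compete because a six-membered closure would need a tetrasubstituted alkene.

Step 8
Reactants: 15 (1S,2E)-1-[(2S)-4-(bromomethyl)-5-oxo-2,5-dihydrofuran-2-yl]-2-methylbut-2-en-1-yl 2-methylpropanoate; 4 (2R,3R)-3,7-dimethyl-1-oxooct-6-en-2-yl 3-methylbutanoate
Product: 17 (1S,2E)-1-[(2S,3R)-3-[(1R,2R,3R)-1-hydroxy-3,7-dimethyl-2-(3-methylbutanoyloxy)oct-6-en-1-yl]-4-methylidene-5-oxooxolan-2-yl]-2-methylbut-2-en-1-yl 2-methylpropanoate, via allylchromium 16 (not isolated)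
Conditions: CrCl2 (4 equiv), THF, 0 °C to rt, 15 and 4 added together; aq NH4Cl work-up
Reagents that add atoms: none
Why: Nozaki–Hiyama-type Barbier allylation; divalent chromium turns the allylic bromide into an allylchromium that attacks the aldehyde through ring carbon C7, anti to the C6 side chain, via a chair transition state with the aldehyde residue equatorial, which moves the alkene to the exocyclic methylene and sets C7 (R) and C8 (R), the butenolide face bias being expected to override the weak Felkin preference of the β-branched α-acyloxy aldehyde.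

Step 9
Reactants: 17 (1S,2E)-1-[(2S,3R)-3-[(1R,2R,3R)-1-hydroxy-3,7-dimethyl-2-(3-methylbutanoyloxy)oct-6-en-1-yl]-4-methylidene-5-oxooxolan-2-yl]-2-methylbut-2-en-1-yl 2-methylpropanoate
Product: 19 (1R)-1-[(2S,3R)-3-[(1R,2R,3R)-1-hydroxy-3-methyl-2-(3-methylbutanoyloxy)-6-oxohexyl]-4-methylidene-5-oxooxolan-2-yl]-2-oxopropyl 2-methylpropanoate, via bis-ozonide 18 (not isolated)
Conditions: O3 (2 equiv, Sudan Red 7B end-point), CH2Cl2, −78 °C; then Me2S, −78 °C to rt; crude used directly
Reagents that add atoms: ozone, [O-][O+]=O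
Why: Chemoselective ozonolysis; the two electron-rich trisubstituted alkenes react far faster than the electron-poor α-methylene lactone, so the C3 aldehyde and the C4 methyl ketone are unmasked in one operation.

Step 10
Reactants: 19 (1R)-1-[(2S,3R)-3-[(1R,2R,3R)-1-hydroxy-3-methyl-2-(3-methylbutanoyloxy)-6-oxohexyl]-4-methylidene-5-oxooxolan-2-yl]-2-oxopropyl 2-methylpropanoate
Product: 20 (4R,5R,6S,7R,8R,9R,10R)-4,8-dihydroxy-5-(2-methylpropanoyloxy)-9-(3-methylbutanoyloxy)-3-oxogermacr-11(13)-en-12,6-olide (CNP0203887.1)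
Conditions: 2-(pentafluorophenyl)-6,7-dihydro-5H-pyrrolo[2,1-c][1,2,4]triazol-2-ium tetrafluoroborate (30 mol %), Et3N (30 mol %), toluene, 60 °C, syringe-pump addition to 2 mM
Reagents that add atoms: none
Why: Proposed new method: the carbene adds to the C3 aldehyde to give a Breslow intermediate whose nucleophilic C3 attacks the C4 methyl ketone (activated by the α-acyloxy group) in a ten-membered crossed benzoin closure, anti to the C5–O bond (polar Felkin–Anh), which places the new C4 hydroxyl anti to the 5-isobutyrate (4R), and the α-ketol releases the catalyst; the closest known reactions are the NHC-catalysed intramolecular aldehyde–ketone benzoin forming five- and six-membered rings and thiazolium-catalysed acyl-anion macrocyclisations.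

**Compound list**
1 | 3-methylbutanoyl chloride | CC(C)CC(=O)Cl | starting material
2 | bis(3-methylbutanoyl) peroxide | CC(C)CC(=O)OOC(=O)CC(C)C | intermediate
3 | (R)-citronellal, (3R)-3,7-dimethyloct-6-enal | C[C@H](CCC=C(C)C)CC=O | starting material
4 | (2R,3R)-3,7-dimethyl-1-oxooct-6-en-2-yl 3-methylbutanoate | O=C[C@H](OC(=O)CC(C)C)[C@H](C)CCC=C(C)C | intermediate
5 | (E)-2-methylbut-2-enal (tiglaldehyde) | C/C=C(\C)C=O | starting material
6 | 3-(methoxymethoxy)prop-1-ene | C=CCOCOC | starting material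
7 | (Z)-3-(methoxymethoxy)allyllithium | [Li]C/C=C\OCOC | intermediate
8 | B-[(Z)-3-(methoxymethoxy)allyl]bis[(1S,2R,3S,5S)-2,6,6-trimethylbicyclo[3.1.1]heptan-3-yl]borane (isopinocampheyl groups as in (+)-Ipc2BOMe) | COCO/C=C\CB([C@H]1C[C@H]2C[C@@H]([C@@H]1C)C2(C)C)[C@H]1C[C@H]2C[C@@H]([C@@H]1C)C2(C)C | intermediate
9 | (3S,4S,5E)-3-(methoxymethoxy)-5-methylhepta-1,5-dien-4-ol | C=C[C@H](OCOC)[C@@H](O)/C(C)=C/C | intermediate
10 | (3S,4S,5E)-3-(methoxymethoxy)-5-methylhepta-1,5-dien-4-yl 2-methylpropanoate | C=C[C@H](OCOC)[C@@H](OC(=O)C(C)C)/C(C)=C/C | intermediate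
11 | (3S,4S,5E)-3-hydroxy-5-methylhepta-1,5-dien-4-yl 2-methylpropanoate | C=C[C@H](O)[C@@H](OC(=O)C(C)C)/C(C)=C/C | intermediate
12 | 2-(bromomethyl)prop-2-enoic acid | C=C(CBr)C(=O)O | starting material
13 | 2-(bromomethyl)prop-2-enoyl chloride | C=C(CBr)C(=O)Cl | intermediate
14 | (3S,4S,5E)-5-methyl-4-(2-methylpropanoyloxy)hepta-1,5-dien-3-yl 2-(bromomethyl)prop-2-enoate | C=C[C@H](OC(=O)C(=C)CBr)[C@@H](OC(=O)C(C)C)/C(C)=C/C | intermediate
15 | (1S,2E)-1-[(2S)-4-(bromomethyl)-5-oxo-2,5-dihydrofuran-2-yl]-2-methylbut-2-en-1-yl 2-methylpropanoate | O=C1O[C@H]([C@@H](OC(=O)C(C)C)/C(C)=C/C)C=C1CBr | intermediate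
16 | allylchromium dichloride derived from 15 (trivalent chromium on C13) | O=C1O[C@H]([C@@H](OC(=O)C(C)C)/C(C)=C/C)C=C1C[Cr](Cl)Cl | intermediate
17 | (1S,2E)-1-[(2S,3R)-3-[(1R,2R,3R)-1-hydroxy-3,7-dimethyl-2-(3-methylbutanoyloxy)oct-6-en-1-yl]-4-methylidene-5-oxooxolan-2-yl]-2-methylbut-2-en-1-yl 2-methylpropanoate | C=C1C(=O)O[C@H]([C@@H](OC(=O)C(C)C)/C(C)=C/C)[C@H]1[C@@H](O)[C@H](OC(=O)CC(C)C)[C@H](C)CCC=C(C)C | intermediate
18 | bis(1,2,4-trioxolane) (bis-ozonide) of 17, ozonide carbons as mixtures | C=C1C(=O)O[C@H]([C@@H](OC(=O)C(C)C)C2(C)OOC(C)O2)[C@H]1[C@@H](O)[C@H](OC(=O)CC(C)C)[C@H](C)CCC1OOC(C)(C)O1 | intermediate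
19 | (1R)-1-[(2S,3R)-3-[(1R,2R,3R)-1-hydroxy-3-methyl-2-(3-methylbutanoyloxy)-6-oxohexyl]-4-methylidene-5-oxooxolan-2-yl]-2-oxopropyl 2-methylpropanoate | C=C1C(=O)O[C@H]([C@@H](OC(=O)C(C)C)C(C)=O)[C@H]1[C@@H](O)[C@H](OC(=O)CC(C)C)[C@H](C)CCC=O | intermediate
20 | (4R,5R,6S,7R,8R,9R,10R)-4,8-dihydroxy-5-(2-methylpropanoyloxy)-9-(3-methylbutanoyloxy)-3-oxogermacr-11(13)-en-12,6-olide | C=C1C(=O)O[C@H]2[C@H]1[C@@H](O)[C@H](OC(=O)CC(C)C)[C@H](C)CCC(=O)[C@](C)(O)[C@@H]2OC(=O)C(C)C | target

**Totals**
Total step count: 10. Longest linear sequence: 8 (steps 3 to 10).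

**Three steps most likely to fail**

Step 10 (macrocyclic benzoin). The ten-membered closure may lose to oligomers, the Breslow intermediate or the free carbene may add to the α-methylene lactone (Stetter-type), and C4 selectivity rests on substrate control; 19 can also rest as a six-membered hemiketal between the C8 hydroxyl and the C4 ketone. Fallback, from 17 back to 20: remove the Michael acceptor before the key step. Dimethylamine in THF at 0 °C adds to the methylene lactone of 17 to give the 13-(dimethylamino)-11,13-dihydro adduct F1. Ozonolysis of F1 as its trifluoroacetate salt (Me2S work-up, then NaHCO3 wash) gives the amino keto-aldehyde F2. The same carbene-catalysed benzoin closure on F2 gives the 13-(dimethylamino)-11,13-dihydro macrocycle F3. MeI in MeOH converts F3 to the trimethylammonium iodide F4, and aqueous NaHCO3 eliminates trimethylamine to restore the methylene lactone, giving 20.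

Step 8 (allylchromium addition). The desired 8,9-syn product is the anti-Felkin one for aldehyde 4, so the butenolide face bias and the aldehyde bias oppose each other. Translactonisation to O8 and O9-to-O8 acyl shift are further risks. Fallback, from 15 and 4 back to 17: set C8 by reduction, not by addition. If the coupling gives mainly the C8 epimer, (8S)-alcohol F5, Dess–Martin periodinane in CH2Cl2 buffered with NaHCO3 oxidises it to the C8 ketone F6. NaBH4 with CeCl3 in MeOH at −78 °C then reduces the ketone only (no conjugate reduction), with hydride delivered anti to the C9 acyloxy group (polar Felkin–Anh), which gives the 8,9-syn alcohol 17.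

Step 2 (α-acyloxylation with an aliphatic diacyl peroxide). The peroxide is less electrophilic and more prone to radical decay than dibenzoyl peroxide, and 4 can epimerise at C9. Fallback, from 3 back to 4, with C9 set by proline-catalysed aminoxylation. Treatment of 3 with nitrosobenzene and L-proline in CHCl3 at 4 °C, then NaBH4, gives (2R,3R)-3,7-dimethyl-2-(anilinooxy)oct-6-en-1-ol F7. Zn in AcOH cleaves the N–O bond to give (2R,3R)-3,7-dimethyloct-6-ene-1,2-diol F8. TBSCl and imidazole silylate the primary hydroxyl to give the silyl ether F9. Isovaleryl chloride, pyridine and DMAP give the silyl ether ester F10. HF·pyridine in THF removes the silyl group without acyl shift to give (2R,3R)-1-hydroxy-3,7-dimethyloct-6-en-2-yl 3-methylbutanoate F11. Dess–Martin periodinane then gives 4.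

**Further compounds**
F1 | step 10 | 13-(dimethylamino)-11,13-dihydro adduct of 17 (C11 epimers) | CN(C)CC1C(=O)O[C@H]([C@@H](OC(=O)C(C)C)/C(C)=C/C)[C@H]1[C@@H](O)[C@H](OC(=O)CC(C)C)[C@H](C)CCC=C(C)C
F2 | step 10 | 13-(dimethylamino)-11,13-dihydro analogue of 19 (amino keto-aldehyde) | CN(C)CC1C(=O)O[C@H]([C@@H](OC(=O)C(C)C)C(C)=O)[C@H]1[C@@H](O)[C@H](OC(=O)CC(C)C)[C@H](C)CCC=O
F3 | step 10 | 13-(dimethylamino)-11,13-dihydro analogue of 20 | CN(C)CC1C(=O)O[C@H]2[C@H]1[C@@H](O)[C@H](OC(=O)CC(C)C)[C@H](C)CCC(=O)[C@](C)(O)[C@@H]2OC(=O)C(C)C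
F4 | step 10 | trimethylammonium iodide of F3 | C[N+](C)(C)CC1C(=O)O[C@H]2[C@H]1[C@@H](O)[C@H](OC(=O)CC(C)C)[C@H](C)CCC(=O)[C@](C)(O)[C@@H]2OC(=O)C(C)C.[I-]
F5 | step 8 | C8 epimer of 17, (8S)-alcohol | C=C1C(=O)O[C@H]([C@@H](OC(=O)C(C)C)/C(C)=C/C)[C@H]1[C@H](O)[C@H](OC(=O)CC(C)C)[C@H](C)CCC=C(C)C
F6 | step 8 | C8 ketone derived from F5 | C=C1C(=O)O[C@H]([C@@H](OC(=O)C(C)C)/C(C)=C/C)[C@H]1C(=O)[C@H](OC(=O)CC(C)C)[C@H](C)CCC=C(C)C
F7 | step 2 | (2R,3R)-3,7-dimethyl-2-(anilinooxy)oct-6-en-1-ol | OC[C@H](ONc1ccccc1)[C@H](C)CCC=C(C)C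
F8 | step 2 | (2R,3R)-3,7-dimethyloct-6-ene-1,2-diol | OC[C@H](O)[C@H](C)CCC=C(C)C
F9 | step 2 | (2R,3R)-1-(tert-butyldimethylsilyloxy)-3,7-dimethyloct-6-en-2-ol | CC(C)(C)[Si](C)(C)OC[C@H](O)[C@H](C)CCC=C(C)C
F10 | step 2 | (2R,3R)-1-(tert-butyldimethylsilyloxy)-3,7-dimethyloct-6-en-2-yl 3-methylbutanoate | CC(C)(C)[Si](C)(C)OC[C@H](OC(=O)CC(C)C)[C@H](C)CCC=C(C)C
F11 | step 2 | (2R,3R)-1-hydroxy-3,7-dimethyloct-6-en-2-yl 3-methylbutanoate | OC[C@H](OC(=O)CC(C)C)[C@H](C)CCC=C(C)C
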